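**Retrosynthetic overview**

1. The 1,2-dioxepine is the ring tautomer of an (11S)-11-hydroperoxy-12E-ene-15,16-dial. It is closed last by addition of the C11–OOH to the C15 aldehyde; C12=C13 comes from a Wittig reaction of an 11-silylperoxy-12-aldehyde with a formyl ylide.
2. The C11–O bond comes from a singlet-oxygen silatropic ene reaction of the C11=C12 silyl enol ether, with the face set by the C9 stereocentre.
3. Ring B is adjusted from a 7-ene (α-epoxide → 8(17)-en-7α-ol → 7-one → 7β-ol). C11 is attached to the C9 ketone through a spiro-epoxide and Meinwald shift, and C12 through an alkyne.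
4. Structural feature: ring B (C5–C10, with the C8 methyl and the C9 carbonyl) is the ring of (R)-carvone. Ring A is closed by forming C3–C4 at the C4 gem-dimethyl carbon: hydrogen-atom transfer to the isopropenyl group, then 6-endo radical addition to a vinyl ketone.
5. Ring order: B (chiral pool) → A (radical cyclisation, step 4) → dioxepine (hemiperacetal, step 22).

Key step: step 4

Remarks on the chemistry: labdane numbering is used for all decalin compounds (C17 = 8-methyl/exocyclic methylene carbon, C20 = angular methyl). The hemiperacetal carbon C15 is assumed to equilibrate through the open hydroperoxy dialdehyde, the (15R) epimer of the target being the one delivered by this equilibrium.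

**Step 1**
Reactants: 1 (R)-(−)-carvone; 2 iodomethane
Product: 3 trans-6-methylcarvone
Conditions: LDA, THF, −78 °C; MeI, −78 → 0 °C
Reagents that add atoms: iodomethane (2), CI
Why: Kinetic α′-deprotonation gives the cross-conjugated enolate, which is C-methylated anti to the neighbouring isopropenyl group (enolate alkylation); this centre is re-enolised in step 2, so its epimer ratio does not matter.

**Step 2**
Reactants: 3 trans-6-methylcarvone; 4 acrolein
Product: 5 6-(1-hydroxyallyl)-6-methylcarvone (hydroxyallyl anti to isopropenyl, both carbinol epimers)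
Conditions: LDA, THF, −78 °C; acrolein, −78 °C; AcOH quench at −78 °C
Reagents that add atoms: acrolein (4), C=CC=O
Why: Aldol 1,2-addition of the tetrasubstituted lithium enolate to the enal should occur on the face opposite the adjacent isopropenyl group, which fixes the quaternary carbon (later C10) with the new chain trans to isopropenyl, and the cold quench prevents retro-aldol.

**Step 3**
Reactants: 5 6-(1-hydroxyallyl)-6-methylcarvone
Product: 6 6-acryloyl-6-methyl-(R)-carvone (acryloyl trans to isopropenyl)
Conditions: Dess–Martin periodinane, CH2Cl2, 0 °C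
Reagents that add atoms: none
Why: Dess–Martin oxidation converts the allylic alcohol into the vinyl ketone under non-basic conditions, and the quaternary carbon between the two carbonyls cannot enolise.

**Step 4**
Reactants: 6 6-acryloyl-6-methyl-(R)-carvone
Product: 7 11-nordrim-7-ene-1,9-dione (trans-decalin, 5α-H, 10β-CH3, C4 gem-dimethyl)
Conditions: Fe(acac)3, PhSiH3, EtOH/(CH2OH)2, 60 °C
Reagents that add atoms: none
Why: An iron hydride formed from Fe(acac)3 and PhSiH3 transfers a hydrogen atom to the CH2 terminus of the isopropenyl group, creating the second C4 methyl and a nucleophilic tertiary C4 radical; this adds to the unsubstituted β-carbon C3 of the vinyl ketone, and the α-keto radical is reduced and protonated by the alcohol solvent. The closest known reaction type is the iron-hydride HAT-initiated reductive olefin coupling (radical conjugate addition of an unactivated alkene to an enone) in its intramolecular form. Ring A (C1–C2–C3–C4–C5–C10) closes in the 6-endo-trig mode, the 5-exo alternative being attack at the electron-poor α-carbon C2. No stereocentre is created: C4 becomes a gem-dimethyl carbon and C2 a methylene, and the trans ring fusion follows from the C5 and C10 centres of steps 1–2, whose trans-diequatorial isopropenyl and acryloyl groups can only bridge to a trans-decalin. The step needs HAT to the 1,1-disubstituted alkene rather than to either enone, and attack at C3 rather than C2; the first is secured by the preference of the metal hydride for the most electron-rich alkene, the second by the polarity match of a nucleophilic radical with an unhindered enone terminus.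

**Step 5**
Reactants: 7 11-nordrim-7-ene-1,9-dione
Product: 8 1-(trifluoromethanesulfonyloxy)-11-nordrima-1,7-dien-9-one
Conditions: KHMDS, THF, −78 °C; PhNTf2, −78 → 0 °C
Reagents that add atoms: N-phenylbis(trifluoromethanesulfonimide), O=S(=O)(N(c1ccccc1)S(=O)(=O)C(F)(F)F)C(F)(F)F
Why: C2 carries the only kinetically accessible α-hydrogens (C10 is quaternary and the enone can only lose a γ-hydrogen), so enolate O-sulfonylation should give the C1 enol triflate regioselectively.

**Step 6**
Reactants: 8 1-(trifluoromethanesulfonyloxy)-11-nordrima-1,7-dien-9-one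
Product: 9 11-nordrima-1,7-dien-9-one
Conditions: Pd(OAc)2 (cat.), PPh3, HCO2H, Bu3N, DMF, 60 °C
Reagents that add atoms: none
Why: Palladium-catalysed formate reduction of the vinyl triflate (oxidative addition, formate exchange, decarboxylation, reductive elimination) replaces C1–O by C1–H without touching the enone.

**Step 7**
Reactants: 9 11-nordrima-1,7-dien-9-one
Product: 10 11-nordrim-7-en-9-one
Conditions: H2 (1 atm), RhCl(PPh3)3 (cat.), benzene, rt
Reagents that add atoms: none
Why: Homogeneous hydrogenation with Wilkinson's catalyst reduces the cis-disubstituted C1=C2 alkene much faster than the trisubstituted, conjugated C7=C8 alkene.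

**Step 8**
Reactants: 10 11-nordrim-7-en-9-one; 11 trimethylsulfonium iodide
Product: 12 9β,11-epoxydrim-7-ene (spiro-epoxide, CH2 α, O β)
Conditions: Me3S+ I−, n-BuLi, THF, −10 °C → rt
Reagents that add atoms: trimethylsulfonium iodide (11), C[S+](C)C.[I-]
Why: In the Corey–Chaykovsky epoxidation, dimethylsulfonium methylide adds 1,2 and irreversibly to the enone carbonyl along the axial α trajectory, away from the C10 methyl, so the new CH2 is α and the oxygen β.

**Step 9**
Reactants: 12 9β,11-epoxydrim-7-ene
Product: 13 drim-7-en-11-al (drimenal; 9α-H, 9β-CHO)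
Conditions: BF3·OEt2 (cat.), CH2Cl2, −78 °C; NaHCO3 (aq) quench
Reagents that add atoms: none
Why: In the Meinwald rearrangement the Lewis acid opens the allylic tertiary C9–O bond while a hydride shifts from C11 to C9 anti to the departing oxygen, which should give the β,γ-unsaturated aldehyde with 9α-H; it is carried on at once without contact with base.

**Step 10**
Reactants: 13 drim-7-en-11-al; 14 trimethylsilyldiazomethane
Product: 15 13,14,15,16-tetranorlabd-7-en-11-yne
Conditions: TMSCHN2, LDA, THF, −78 °C → rt
Reagents that add atoms: trimethylsilyldiazomethane (14), C[Si](C)(C)C=[N+]=[N-]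
Why: In the Colvin homologation the lithiated silyldiazomethane adds to the aldehyde at −78 °C faster than it enolises C9, and loss of silanolate and N2 gives an alkylidene carbene that rearranges by 1,2-H shift to the terminal alkyne.

**Step 11**
Reactants: 15 13,14,15,16-tetranorlabd-7-en-11-yne
Product: 16 7α,8α-epoxy-13,14,15,16-tetranorlabd-11-yne
Conditions: mCPBA, CH2Cl2, 0 °C
Reagents that add atoms: 3-chloroperbenzoic acid, O=C(OO)c1cccc(Cl)c1
Why: Prilezhaev epoxidation takes the electron-rich trisubstituted C7=C8 alkene (the alkyne is inert) from the α-face, because the β-face is screened by the axial C10 methyl and the β substituent at C9.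

**Step 12**
Reactants: 16 7α,8α-epoxy-13,14,15,16-tetranorlabd-11-yne
Product: 17 13,14,15,16-tetranorlabd-8(17)-en-11-yn-7α-ol
Conditions: Et2Al(TMP) (from LiTMP, Et2AlCl; excess), toluene, 0 °C
Reagents that add atoms: none
Why: In this base-mediated epoxide-to-allylic-alcohol isomerisation the aluminium amide binds the epoxide oxygen and removes a syn β-hydrogen from the least hindered site, the C17 methyl, through a cyclic transition state, giving the exocyclic alkene with C7–O retained as 7α-OH (the excess covers the acetylenic C–H).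

**Step 13**
Reactants: 17 13,14,15,16-tetranorlabd-8(17)-en-11-yn-7α-ol
Product: 18 13,14,15,16-tetranorlabd-8(17)-en-11-yn-7-one
Conditions: Dess–Martin periodinane, CH2Cl2, 0 °C
Reagents that add atoms: none
Why: Dess–Martin oxidation of the allylic alcohol gives the exo-methylene enone under neutral conditions that should not move the double bond into the ring.

**Step 14**
Reactants: 18 13,14,15,16-tetranorlabd-8(17)-en-11-yn-7-one
Product: 19 13,14,15,16-tetranorlabd-8(17)-en-11-yn-7β-ol
Conditions: NaBH4, CeCl3·7H2O, MeOH, −78 °C
Reagents that add atoms: none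
Why: In the Luche 1,2-reduction the small hydride attacks axially from the open α-face (only H-5α and H-9α are axial there), so the new hydroxyl is equatorial and β.

**Step 15**
Reactants: 19 13,14,15,16-tetranorlabd-8(17)-en-11-yn-7β-ol
Product: 20 7β-triethylsilyloxy-13,14,15,16-tetranorlabd-8(17)-en-11-yne
Conditions: TESCl, imidazole, DMF, 0 °C → rt
Reagents that add atoms: chlorotriethylsilane, CC[Si](Cl)(CC)CC
Why: Standard silylation of the secondary alcohol gives an ether that survives steps 16–21 and is removed by the mild acid of step 22.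

**Step 16**
Reactants: 20 7β-triethylsilyloxy-13,14,15,16-tetranorlabd-8(17)-en-11-yne
Product: 22 7β-triethylsilyloxy-13,14,15,16-tetranorlabd-8(17)-en-12-al, via (E)-alkenyl(dicyclohexyl)borane 21 (not isolated)
Conditions: Cy2BH (from BH3·SMe2, cyclohexene), THF, 0 °C; then H2O2, pH 7 phosphate buffer, 0 °C
Reagents that add atoms: hydrogen peroxide, OO
Why: The bulky dialkylborane adds anti-Markovnikov to the terminal alkyne far faster than to the hindered 1,1-disubstituted exocyclic alkene, and buffered oxidation of the alkenylborane gives the enol and hence the aldehyde (alkyne hydroboration–oxidation).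

**Step 17**
Reactants: 22 7β-triethylsilyloxy-13,14,15,16-tetranorlabd-8(17)-en-12-al
Product: 23 7β,12-bis(triethylsilyloxy)-13,14,15,16-tetranorlabda-8(17),11-diene (mainly 11Z)
Conditions: TESOTf, Et3N, CH2Cl2, −78 → 0 °C
Reagents that add atoms: triethylsilyl trifluoromethanesulfonate, CC[Si](CC)(CC)OS(=O)(=O)C(F)(F)F
Why: Soft enolisation of the aldehyde by silyl triflate and amine gives the silyl enol ether, and both geometric isomers are usable in step 18.

**Step 18**
Reactants: 23 7β,12-bis(triethylsilyloxy)-13,14,15,16-tetranorlabda-8(17),11-diene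
Product: 24 (11R)-7β-triethylsilyloxy-11-(triethylsilylperoxy)-13,14,15,16-tetranorlabd-8(17)-en-12-al
Conditions: O2, hν (visible), tetraphenylporphyrin (cat.), CH2Cl2, −78 °C
Reagents that add atoms: dioxygen, O=O
Why: In the silatropic (Schenck-type) ene reaction singlet oxygen bonds to C11 while silicon migrates from the enol oxygen to the terminal peroxy oxygen and the C12 aldehyde is unveiled; allylic 1,3-strain holds C9–H in the alkene plane, so O2 should approach C11 from the side of sp2 C8 rather than quaternary C10, which gives the C11–O arrangement of the target (11R here by CIP priorities, 11S in the target), and the exocyclic alkene, 1,1-disubstituted and deactivated by the allylic silyloxy group, reacts far more slowly.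

**Step 19**
Reactants: 25 3-bromo-1,1-dimethoxypropane; 26 triphenylphosphine
Product: 27 (3,3-dimethoxypropyl)triphenylphosphonium bromide
Conditions: MeCN, 80 °C
Reagents that add atoms: triphenylphosphine (26), c1ccc(cc1)P(c1ccccc1)c1ccccc1
Why: SN2 quaternisation of the phosphine by the primary bromide, with the acetal untouched in the absence of acid.

**Step 20**
Reactants: 27 (3,3-dimethoxypropyl)triphenylphosphonium bromide; 28 ethyl formate
Product: 30 4,4-dimethoxy-2-(triphenyl-λ5-phosphanylidene)butanal, via non-stabilised ylide 29 (not isolated)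
Conditions: KOtBu (2 equiv), THF, 0 °C; HCO2Et, 0 °C → rt
Reagents that add atoms: ethyl formate (28), CCOC=O
Why: The phosphorus ylide is C-formylated by the formate ester and the resulting acylphosphonium is deprotonated by the second equivalent of base to the stabilised formyl ylide (ylide acylation).

**Step 21**
Reactants: 24 (11R)-11-(triethylsilylperoxy)-12-aldehyde; 30 4,4-dimethoxy-2-(triphenyl-λ5-phosphanylidene)butanal
Product: 31 (11S,12E)-15,15-dimethoxy-7β-triethylsilyloxy-11-(triethylsilylperoxy)labda-8(17),12-dien-16-al
Conditions: benzene, 45 °C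
Reagents that add atoms: 4,4-dimethoxy-2-(triphenyl-λ5-phosphanylidene)butanal (30), O=CC(CC(OC)OC)=P(c1ccccc1)(c1ccccc1)c1ccccc1
Why: Wittig olefination with a formyl-stabilised ylide should give the E-2-substituted enal (C11 trans to CHO) under neutral conditions mild enough to preserve the O–O bond and the acidic C11–H of the α-peroxy aldehyde.

**Step 22**
Reactants: 31 (11S,12E)-15,15-dimethoxy-7β-triethylsilyloxy-11-(triethylsilylperoxy)labda-8(17),12-dien-16-al
Product: 33 CNP0269954.2, via open-chain hydroperoxy dialdehyde 32 (not isolated)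
Conditions: AcOH/THF/H2O (3:1:1), rt
Reagents that add atoms: water, O
Why: Mild aqueous acid removes both triethylsilyl groups and hydrolyses the dimethyl acetal, and the freed C11 hydroperoxide adds to the C15 aldehyde (hemiperacetal formation by ring–chain tautomerism); the E enal geometry allows ring closure only toward C15, C11 is untouched, and C15 settles as the equilibrium epimer.

**Compound list**

1 | (R)-(−)-carvone | CC1=CC[C@H](CC1=O)C(C)=C | starting material
2 | iodomethane | CI | starting material
3 | trans-6-methylcarvone (methyl anti to isopropenyl; minor cis epimer carried along) | CC1=CC[C@@H](C(C)=C)[C@H](C)C1=O | intermediate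
4 | acrolein | C=CC=O | starting material
5 | 6-(1-hydroxyallyl)-6-methylcarvone (hydroxyallyl anti to isopropenyl; carbinol centre unassigned, both epimers) | CC1=CC[C@@H](C(C)=C)[C@](C)(C(O)C=C)C1=O | intermediate
6 | 6-acryloyl-6-methyl-(R)-carvone (acryloyl trans to isopropenyl) | CC1=CC[C@@H](C(C)=C)[C@](C)(C(=O)C=C)C1=O | intermediate
7 | 11-nordrim-7-ene-1,9-dione (trans-decalin, 5α-H, 10β-CH3) | CC1=CC[C@H]2C(C)(C)CCC(=O)[C@]2(C)C1=O | intermediate
8 | 1-(trifluoromethanesulfonyloxy)-11-nordrima-1,7-dien-9-one | CC1=CC[C@H]2C(C)(C)CC=C(OS(=O)(=O)C(F)(F)F)[C@]2(C)C1=O | intermediate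
9 | 11-nordrima-1,7-dien-9-one | CC1=CC[C@H]2C(C)(C)CC=C[C@]2(C)C1=O | intermediate
10 | 11-nordrim-7-en-9-one | CC1=CC[C@H]2C(C)(C)CCC[C@]2(C)C1=O | intermediate
11 | trimethylsulfonium iodide | C[S+](C)C.[I-] | starting material
12 | 9β,11-epoxydrim-7-ene (spiro-epoxide, CH2 α, O β) | CC1=CC[C@H]2C(C)(C)CCC[C@]2(C)[C@]13CO3 | intermediate
13 | drim-7-en-11-al (9α-H, 9β-CHO) | CC1=CC[C@H]2C(C)(C)CCC[C@]2(C)[C@H]1C=O | intermediate
14 | trimethylsilyldiazomethane | C[Si](C)(C)C=[N+]=[N-] | starting material
15 | 13,14,15,16-tetranorlabd-7-en-11-yne (9α-H) | C#C[C@H]1C(C)=CC[C@H]2C(C)(C)CCC[C@]12C | intermediate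
16 | 7α,8α-epoxy-13,14,15,16-tetranorlabd-11-yne | C#C[C@H]1[C@]2(C)O[C@@H]2C[C@H]2C(C)(C)CCC[C@]12C | intermediate
17 | 13,14,15,16-tetranorlabd-8(17)-en-11-yn-7α-ol | C=C1[C@H](C#C)[C@@]2(C)CCCC(C)(C)[C@@H]2C[C@H]1O | intermediate
18 | 13,14,15,16-tetranorlabd-8(17)-en-11-yn-7-one | C=C1[C@H](C#C)[C@@]2(C)CCCC(C)(C)[C@@H]2CC1=O | intermediate
19 | 13,14,15,16-tetranorlabd-8(17)-en-11-yn-7β-ol | C=C1[C@H](C#C)[C@@]2(C)CCCC(C)(C)[C@@H]2C[C@@H]1O | intermediate
20 | 7β-triethylsilyloxy-13,14,15,16-tetranorlabd-8(17)-en-11-yne | C=C1[C@H](C#C)[C@@]2(C)CCCC(C)(C)[C@@H]2C[C@@H]1O[Si](CC)(CC)CC | intermediate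
21 | (E)-alkenyl(dicyclohexyl)borane at C12 of 20 | C=C1[C@H](/C=C/B(C2CCCCC2)C2CCCCC2)[C@@]2(C)CCCC(C)(C)[C@@H]2C[C@@H]1O[Si](CC)(CC)CC | intermediate
22 | 7β-triethylsilyloxy-13,14,15,16-tetranorlabd-8(17)-en-12-al | C=C1[C@H](CC=O)[C@@]2(C)CCCC(C)(C)[C@@H]2C[C@@H]1O[Si](CC)(CC)CC | intermediate
23 | (11Z)-7β,12-bis(triethylsilyloxy)-13,14,15,16-tetranorlabda-8(17),11-diene | C=C1[C@H](/C=C\O[Si](CC)(CC)CC)[C@@]2(C)CCCC(C)(C)[C@@H]2C[C@@H]1O[Si](CC)(CC)CC | intermediate
24 | (11R)-7β-triethylsilyloxy-11-(triethylsilylperoxy)-13,14,15,16-tetranorlabd-8(17)-en-12-al | C=C1[C@H]([C@H](C=O)OO[Si](CC)(CC)CC)[C@@]2(C)CCCC(C)(C)[C@@H]2C[C@@H]1O[Si](CC)(CC)CC | intermediate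
25 | 3-bromo-1,1-dimethoxypropane | COC(CCBr)OC | starting material
26 | triphenylphosphine | c1ccc(cc1)P(c1ccccc1)c1ccccc1 | starting material
27 | (3,3-dimethoxypropyl)triphenylphosphonium bromide | COC(CC[P+](c1ccccc1)(c1ccccc1)c1ccccc1)OC.[Br-] | intermediate
28 | ethyl formate | CCOC=O | starting material
29 | (3,3-dimethoxypropylidene)triphenylphosphorane | COC(CC=P(c1ccccc1)(c1ccccc1)c1ccccc1)OC | intermediate
30 | 4,4-dimethoxy-2-(triphenyl-λ5-phosphanylidene)butanal | O=CC(CC(OC)OC)=P(c1ccccc1)(c1ccccc1)c1ccccc1 | intermediate
31 | (11S,12E)-15,15-dimethoxy-7β-triethylsilyloxy-11-(triethylsilylperoxy)labda-8(17),12-dien-16-al | C=C1[C@H]([C@H](/C=C(\CC(OC)OC)C=O)OO[Si](CC)(CC)CC)[C@@]2(C)CCCC(C)(C)[C@@H]2C[C@@H]1O[Si](CC)(CC)CC | intermediate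
32 | (11S,12E)-11-hydroperoxy-7β-hydroxylabda-8(17),12-diene-15,16-dial | C=C1[C@H]([C@H](/C=C(\CC=O)C=O)OO)[C@@]2(C)CCCC(C)(C)[C@@H]2C[C@@H]1O | intermediate
33 | CNP0269954.2, (5S,7S,9R,10S,11S,15R)-11,15-epidioxy-7β,15-dihydroxylabda-8(17),12-dien-16-al | C=C1[C@H]([C@@H]2C=C(C=O)C[C@H](O)OO2)[C@@]2(C)CCCC(C)(C)[C@@H]2C[C@@H]1O | target

**Step count**

Total: 22 steps. Longest linear sequence: 20 steps (steps 1–18, 21, 22); steps 19–20 prepare the ylide.

**Steps most likely to fail**

Step 18. Singlet oxygen may not discriminate well between the two faces of the enol ether, because the C17 methylene on the C8 side is not much smaller than the C1/C20 groups on the C10 side. The perepoxide may also collapse by [2+2] closure to a dioxetane and cleave C11–C12 instead of undergoing silyl migration. The fallback sets out from aldehyde 22 and replaces substrate control by catalyst control. An enamine is formed with catalytic α-methylproline (the antipode that reinforces attack from the C8 side) and oxygenated with O2, hν and tetraphenylporphyrin in DMF at 0 °C to give (11R)-11-hydroperoxy-7β-triethylsilyloxy-13,14,15,16-tetranorlabd-8(17)-en-12-al F1. This is silylated in the same flask with TESCl and imidazole and rejoins the route at 24.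

Step 21. The α-substituted formyl ylide is weakly nucleophilic and the aldehyde is hindered, so olefination may be slow. On prolonged heating the ylide can act as a base on C11–H and trigger Kornblum–DeLaMare loss of the peroxide. The fallback sets out from 24 and uses a more nucleophilic ester ylide. Salt 27 is deprotonated with KOtBu and acylated with methyl chloroformate to give methyl 4,4-dimethoxy-2-(triphenyl-λ5-phosphanylidene)butanoate F2. Wittig reaction of F2 with 24 at room temperature gives the (11S,12E)-methyl enoate F3. Reduction with DIBAL-H in CH2Cl2 at −78 °C, where the silyl peroxide is expected to survive, gives the (11S,12E)-16-alcohol F4. Oxidation of F4 with MnO2 returns to the route at 31.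

Step 9. The epoxide may ionise to a free allyl cation before the hydride shift, and the aldehyde may epimerise at C9 or shift its double bond into conjugation; each erodes the 9α-H configuration. The fallback sets out from enone 10 and sets C9 by hydroboration instead. Addition of Me3SiCH2Li (THF, −78 → 0 °C) gives 9-hydroxy-9-(trimethylsilylmethyl)-11-nordrim-7-ene F5. Peterson elimination with KH gives 9-methylene-11-nordrim-7-ene F6. Hydroboration of the exocyclic methylene with 9-BBN from the α-face, then NaBO3, gives drimenol F7 (9α-H). Dess–Martin oxidation of F7 returns to the route at 13.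

**Further compounds**

F1 | step 18 | (11R)-11-hydroperoxy-7β-triethylsilyloxy-13,14,15,16-tetranorlabd-8(17)-en-12-al | C=C1[C@H]([C@H](C=O)OO)[C@@]2(C)CCCC(C)(C)[C@@H]2C[C@@H]1O[Si](CC)(CC)CC
F2 | step 21 | methyl 4,4-dimethoxy-2-(triphenyl-λ5-phosphanylidene)butanoate | COC(=O)C(CC(OC)OC)=P(c1ccccc1)(c1ccccc1)c1ccccc1
F3 | step 21 | methyl (11S,12E)-15,15-dimethoxy-7β-triethylsilyloxy-11-(triethylsilylperoxy)labda-8(17),12-dien-16-oate | C=C1[C@H]([C@H](/C=C(\CC(OC)OC)C(=O)OC)OO[Si](CC)(CC)CC)[C@@]2(C)CCCC(C)(C)[C@@H]2C[C@@H]1O[Si](CC)(CC)CC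
F4 | step 21 | (11S,12E)-15,15-dimethoxy-7β-triethylsilyloxy-11-(triethylsilylperoxy)labda-8(17),12-dien-16-ol | C=C1[C@H]([C@H](/C=C(\CC(OC)OC)CO)OO[Si](CC)(CC)CC)[C@@]2(C)CCCC(C)(C)[C@@H]2C[C@@H]1O[Si](CC)(CC)CC
F5 | step 9 | 9β-hydroxy-9α-(trimethylsilylmethyl)-11-nordrim-7-ene | CC1=CC[C@H]2C(C)(C)CCC[C@]2(C)[C@]1(O)C[Si](C)(C)C
F6 | step 9 | 9-methylene-11-nordrim-7-ene (drima-7,9(11)-diene) | C=C1C(C)=CC[C@H]2C(C)(C)CCC[C@]12C
F7 | step 9 | drimenol (drim-7-en-11-ol, 9α-H) | CC1=CC[C@H]2C(C)(C)CCC[C@]2(C)[C@H]1CO
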